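## The problem

Neoirietetraol 27 is a trans-fused decalin (rings A and B) that carries a cyclopentane (ring C) on C7 through the C7–C11 single bond, and because C11 and its neighbour C15 are both quaternary, this bond ends at one of two adjacent fully substituted carbons. The eight stereocentres fall into two groups that the C7–C11 bond keeps apart: C1, C4, C5, C7 and C10 on the decalin, and C11, C12 and C14 on ring C. Within the decalin the angular methyl on C10 can govern the others, and within ring C the quaternary C11 can govern C12 and C14, but nothing relays between the two groups, so C11 has to be set against the decalin through enantiopure coupling partners. Both bromines sit on secondary carbons beside a quaternary carbon (C1 beside C10, C14 beside C15), in the configuration whose backside is screened by a methyl group, so displacement of an oxygen leaving group cannot be relied on. The finished bromides are open to elimination, cationic rearrangement and reduction by dissolving metals or strong hydrides. The tertiary alcohols at C4, C5 and C7 are acid-labile and are best introduced late. Their arrangement makes a short endgame possible: the C7 and C5 hydroxyls are 1,3-diaxial on ring A, on the face opposite the C10 methyl, and the C4 hydroxyl is anti to the one on C5. An O–O bridge from C7 to C5 fits the first pair, and capture of a second O2 at C4 from the side away from that bridge fits the third.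

## Retrosynthesis

27 ⇒ 26. The three tertiary hydroxyls are written as the oxygens of two peroxide groups in 26: the C7–O–O–C5 bridge of a 1,2-dioxolane and a C4–OOSiEt3 group. Only O–O bonds are cut. A peroxide costs no protecting-group step because it is what the oxygenation itself delivers. The forward step must reduce O–O bonds without touching C–Br.

26 ⇒ 25. The C7–O, C5–O and C4–O bonds are cut together, back to two molecules of O2 and the skipped diene 25 (C7=C8 and C4=C5). The neighbouring option, epoxidation and hydrolysis at C4–C5 plus a separate hydration at C7, needs three operations and three separate stereochemical arguments. The cascade sets C7, C5 and C4 in one step, each centre relaying to the next through the bridge. 25 has five stereocentres instead of eight and no tertiary alcohol. The forward reaction must start at C7=C8, not at C4=C5, and take up the first O2 axially at C7.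

25 ⇒ 24 ⇒ 22. The C12 carbinol is traced to a ketone, and the C14–Br bond is cut as a conjugate addition of bromide to the ring C enone 22. C14 lies beside the gem-dimethyl carbon C15, so the bond is made by attack on an activated alkene, not by displacement. Enone 22 keeps C11 as its only ring C stereocentre. The forward steps must place bromine cis to the decalinyl group on C11 and deliver hydride to C12 from the methyl face.

22 ⇒ 21 ⇒ 13 + 19. The C7–C11 bond is cut between the alkenyl triflate 13 and the lithium enolate 20 released from 19. This is the convergent cut, dividing the molecule into a twelve-carbon decalin and an eight-carbon ring. A quaternary C11 beside C15 can come from an alkenyl cuprate adding to a cyclopentenone (carbonyl left at C14) or from alkenylation of an enolate (carbonyl left at C12). The second is chosen because it leaves the carbonyl where the target has a hydroxyl and makes C14 reachable by conjugate addition. The C14 silyloxy group in 19 and 21 is a traceless control element: it sets the face of C11 and then leaves by β-elimination to unveil 22. The coupling has to form a bond at an enolate carbon flanked by a quaternary carbon.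

13 ⇒ 11 ⇒ 9 ⇒ 8. These cuts fix the C7–O bond of the enol triflate and the position of both ring alkenes. A C7 ketone that already has the C4=C5 alkene enolises towards the doubly activated C6, which would give the wrong triflate. The C7=C8 enolate is therefore made by hydride addition to C9 of enone 11. 11 comes from the cross-conjugated dienone 9 by kinetic protonation of its extended enolate, which moves C5=C6 to C4=C5, and 9 comes from enone 8 by dehydrogenation.

8 ⇒ 7 ⇒ 6 ⇒ 5 ⇒ 4 ⇒ 3 ⇒ 2 ⇒ 1. The C1–Br stereocentre is traced to C–H bond formation on a bromoalkene (6 to 7), and the C4 methyl to a one-carbon γ-functionalisation of the enone (3 to 4 to 5). A nucleophile that is to leave bromine equatorial at C1 would have to approach this neopentyl carbon parallel to the axial C10 methyl, and a displacement that avoids this approach can only give the axial bromide. Delivery of a hydrogen atom to a C1 radical on the open face gives the equatorial bromide instead. The enone must be masked during this radical step; acetal 6 does so and also makes the only other alkene tetrasubstituted. Compound 1 supplies C10 in the right absolute configuration and oxygen at exactly C1 and C7.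

19 ⇒ 18 ⇒ 17 ⇒ 16 ⇒ 15 ⇒ 14. Three C–CH3 bonds of ring C are cut. Cuprate addition builds the gem-dimethyl carbon (18 to 19). The two alkene methyls of 18 come from iodination and methyl coupling, then cuprate addition and dehydrogenation, of commercial 14. The single stereocentre of 14 becomes the C14 control element.

## Roads not taken

Alternative 1: Ring A is cut at C9–C10 and C5–C6. In the forward direction the 2-substituted butadiene A2, which already carries a brominated and silylated ring C, adds under AlBr3/AlMe3 to the C5=C10 alkene of the silyloxy methylcyclohexenone A3. This gives the cis-fused octalone A1 with C10 quaternary and the C7=C8 alkene in place.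
- Merits: the union is convergent and forms two C–C bonds. The ring C bromide and alcohol are set on a small fragment before any other alkene exists. In this respect it is better than the chosen plan, which has to brominate ring C beside the skipped diene (step 18) and forge the crowded C7–C11 bond by cross-coupling (step 16).
- Weak points: a 2-methylcyclohexenone is a reluctant dienophile, so a strong mixed aluminium Lewis acid is needed. That acid threatens ionisation of the secondary bromide beside the gem-dimethyl carbon and loss of silyl ethers. Two chiral partners meet with facial selectivity that only the C4 silyloxy group of A3 controls.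
- Comparison: A1 still lacks the C4 methyl and all three tertiary oxygens, has C5 as a cis-fused C–H and C1 as a ketone. The C5 hydroxylation, C4 methyl addition, C7 hydration and the C1 bromide would each need separate steps. The chosen plan pays with a longer linear route to 13 but makes the three C–O bonds in one step.

Alternative 2: The C5–C10 and C1–Br bonds are cut together, opening rings A and B to the ten-membered cyclodeca-1(10),4-diene A5 with a silyl group on C5. In the forward direction bromodiethylsulfonium bromopentachloroantimonate attacks the C1=C10 alkene, C5 bonds to C10 across the ring and the silyl group leaves. The product is the bromo octalin acetonide A4 with the C4=C5 alkene.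
- Merits: anti addition across C1=C10 gives the equatorial C1 bromide, cis to the angular methyl, in a single step, together with both rings. The chosen plan needs steps 1, 2, 5, 6 and 7 for the same stereocentre, so this road is clearly better there. A4 also carries the C7 oxygen.
- Weak points: A5 is a medium ring with two trisubstituted ring-trans alkenes, a fully substituted C7 and ring C attached, and its synthesis is long. The facial course of the transannular step depends on the ring conformer. The bromonium ion may also be intercepted by proton loss or form at the vinylsilane.
- Comparison: the C4 and C5 oxygens would still need a separate trans-dihydroxylation. The chosen plan sets against this a commercial enantiopure bicycle, no medium ring, and one step for all three tertiary oxygens.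

Alternative 3: Ring B is cut at C4–C5. In the forward direction a triazolium-derived carbene converts the C4 aldehyde of the keto aldehyde A7 into an acyl anion equivalent that adds to the C5 ketone. This closes ring B and gives the α-hydroxy ketone A6.
- Merits: the most hindered tertiary alcohol (C5) is made by C–C bond formation without peroxides, and the C4 ketone is ready for methyl addition. For certainty of the C5–O bond this road is at least as good as the chosen one.
- Weak points: the trans ring fusion must come from the catalyst. A7 has bromine γ to the aldehyde carbon, so its enol or the basic medium can close a cyclopropane or eliminate HBr. The methyl addition at C4 must give the alcohol anti to the C5 hydroxyl.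
- Comparison: A6 contains only rings A and B. Ring C would have to be joined at C7 afterwards, by the same alkenylation followed by a hydration, so the C7–C11 bond and the C7 alcohol remain open. The chosen plan answers with one radical step for C4, C5 and C7 after the skeleton is complete.

Key step: step 20

Assumption: atom numbers C1–C15 of the target are used for every intermediate, and the saturated C1 carbonyl of 1 is taken to condense with the silyl hydrazine before the conjugated C7 carbonyl, as it does with borohydride and in acetal formation.

## Steps

Step 1
Reactants: 1 (S)-Wieland–Miescher ketone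
Product: 2 C1 N-(tert-butyldimethylsilyl)hydrazone of 1
Conditions: TBSNHNHTBS, Sc(OTf)3 (cat.), CHCl3, 23 → 55 °C
Reagents that add atoms: 1,2-bis(tert-butyldimethylsilyl)hydrazine, CC(C)(C)[Si](C)(C)NN[Si](C)(C)C(C)(C)C
Why: Sc(OTf)3-catalysed condensation with the bis-silyl hydrazine gives the N-silyl hydrazone; the saturated C1 carbonyl is the more electrophilic one (the site selectivity of borohydride reduction and acetalisation of 1), and no stereocentre is touched.

Step 2
Reactants: 2 C1 N-silyl hydrazone
Product: 3 bromo dienone with C1(Br)=C2 bromoalkene and C5=C6 enone
Conditions: Br2, 2-tert-butyl-1,1,3,3-tetramethylguanidine, CH2Cl2, 0 °C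
Reagents that add atoms: bromine, BrBr
Why: Barton vinyl halide synthesis: bromination of the hydrazone leads through a diazo compound to loss of N2 and of the C2 proton; C10 is quaternary, so the alkene can only form towards C2, as with other ketones beside an angular methyl group.

Step 3
Reactants: 3 bromo dienone
Product: 4 C4-methylene dienone
Conditions: CH2(OEt)2, POCl3, NaOAc, CHCl3, reflux
Reagents that add atoms: diethoxymethane, CCOCOCC
Why: Vinylogous Prins-type γ-methylenation: the enone forms its heteroannular dienol ether in situ, which attacks the ethoxymethyl cation at C4, and ethanol is lost; this is the standard route to 6-methylene derivatives of 3-oxo-Δ4 steroids, and C4 is the only γ-carbon of 3.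

Step 4
Reactants: 4 C4-methylene dienone
Product: 5 C4-methyl enone (C4 epimers)
Conditions: H2 (1 atm), RhCl(PPh3)3 (cat.), benzene–EtOH, 23 °C
Reagents that add atoms: none
Why: Homogeneous hydrogenation with RhCl(PPh3)3 reduces the unhindered 1,1-disubstituted alkene and leaves the trisubstituted enone alkene and the bromoalkene; the C4 configuration does not matter because C4 becomes trigonal again in step 5.

Step 5
Reactants: 5 C4-methyl enone
Product: 6 C7 ethylene acetal with tetrasubstituted C4=C5 alkene and C1(Br)=C2 bromoalkene
Conditions: HOCH2CH2OH, p-TsOH (cat.), benzene, reflux (water removed)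
Reagents that add atoms: ethylene glycol, OCCO
Why: Acid-catalysed acetalisation of a β,β-disubstituted enone moves the double bond out of conjugation (as with 3-oxo-Δ4 steroids), here into the tetrasubstituted C4=C5 position; the acetal hides the enone from the radical chemistry of step 6.

Step 6
Reactants: 6 bromoalkene acetal
Product: 7 C7 ethylene acetal with C4=C5 alkene and C1 bromide cis to the C10 methyl
Conditions: Co(acac)2, t-BuOOH, Et3SiH, 1,4-cyclohexadiene, n-PrOH, 23 °C
Reagents that add atoms: none
Why: Cobalt-hydride hydrogen-atom-transfer hydrogenation of an alkenyl bromide: the hydrogen atom adds to C2, and the α-bromo radical at C1 takes its hydrogen from cyclohexadiene on the face opposite the angular methyl, which leaves bromine equatorial and cis to that methyl (the epimer that displacement cannot deliver); the tetrasubstituted alkene is too hindered for hydrogen-atom transfer.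

Step 7
Reactants: 7 bromo acetal
Product: 8 bromo enone (C7 ketone, C5=C6, C4 epimers)
Conditions: 2 M HCl, THF, 40 °C
Reagents that add atoms: water, O
Why: Acetal hydrolysis followed by acid-catalysed return of the double bond into conjugation gives the thermodynamic enone; the secondary bromide is stable to aqueous acid and the C4 epimers again do not matter.

Step 8
Reactants: 8 bromo enone
Product: 9 cross-conjugated dienone (C5=C6 and C8=C9, C4 epimers)
Conditions: DDQ, 1,4-dioxane, reflux
Reagents that add atoms: none
Why: DDQ dehydrogenation of a cyclohexenone at the α′,β′ position under neutral conditions (hydride abstraction from the cross-conjugated enol) is the standard entry to cross-conjugated dienones; C10 is quaternary, so only C8–C9 can be desaturated on that side.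

Step 9
Reactants: 9 cross-conjugated dienone
Product: 11 dienone with C4=C5 and C8=C9 alkenes and C6 methylene, via potassium trienolate 10 (not isolated)
Conditions: t-BuOK, t-BuOH–THF, 23 °C; inverse quench into cold aq. AcOH
Reagents that add atoms: none
Why: Deconjugation by kinetic protonation: t-BuOK removes the γ-proton at C4, and quenching the extended enolate 10 into cold acid protonates the α-carbon C6, which places the alkene in the tetrasubstituted C4=C5 position (known for cross-conjugated cyclohexadienones); the equatorial bromide has no antiperiplanar hydrogen for elimination.

Step 10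
Reactants: 11 deconjugated dienone
Product: 13 C7 enol triflate with C7=C8 and C4=C5 alkenes, via potassium enolate 12 (not isolated)
Conditions: K[s-Bu3BH], THF, −78 °C; then PhNTf2, −78 → 0 °C
Reagents that add atoms: N-phenylbis(trifluoromethanesulfonimide), O=S(=O)(N(c1ccccc1)S(=O)(=O)C(F)(F)F)C(F)(F)F
Why: Conjugate reduction of the β-unsubstituted enone by the hindered borohydride delivers hydride to C9 and gives only the C7=C8 enolate 12, which is sulfonylated on oxygen; deprotonation of a C7 ketone would instead go towards the doubly activated C6.

Step 11
Reactants: 14 (S)-4-(tert-butyldimethylsilyloxy)cyclopent-2-en-1-one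
Product: 15 (S)-4-(tert-butyldimethylsilyloxy)-2-iodocyclopent-2-en-1-one
Conditions: I2, pyridine, CH2Cl2, 0 → 23 °C
Reagents that add atoms: iodine, II
Why: α-Iodination of an enone by conjugate addition of pyridine, iodination of the enolate and elimination (Baylis–Hillman-type sequence); the C4 stereocentre of the ring is not involved.

Step 12
Reactants: 15 iodo enone
Product: 16 (S)-4-(tert-butyldimethylsilyloxy)-2-methylcyclopent-2-en-1-one
Conditions: Me4Sn, PdCl2(PhCN)2 (cat.), AsPh3, CuI, NMP, 80 °C
Reagents that add atoms: tetramethylstannane, C[Sn](C)(C)C
Why: Stille coupling of the α-iodo enone with tetramethyltin, accelerated by CuI and triphenylarsine, is a standard route to 2-alkyl-4-silyloxycyclopentenones.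

Step 13
Reactants: 16 2-methyl enone
Product: 17 (3S,4S)-4-(tert-butyldimethylsilyloxy)-2,3-dimethyl-1-(trimethylsilyloxy)cyclopent-1-ene
Conditions: Me2CuLi, TMSCl, THF, −78 °C; Et3N
Reagents that add atoms: lithium dimethylcuprate, [Li+].C[Cu-]C; chlorotrimethylsilane, C[Si](C)(C)Cl
Why: Cuprate conjugate addition trans to the silyloxy group with in situ silylation of the enolate; the new C3 stereocentre is removed in step 14.

Step 14
Reactants: 17 silyl enol ether
Product: 18 (S)-4-(tert-butyldimethylsilyloxy)-2,3-dimethylcyclopent-2-en-1-one
Conditions: Pd(OAc)2 (cat.), O2 (1 atm), DMSO, 25 °C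
Reagents that add atoms: none
Why: Saegusa–Ito oxidation: the divalent palladium enolate undergoes β-hydride elimination from C3 and restores the enone, now tetrasubstituted; O2 reoxidises palladium and the silyloxy stereocentre is untouched.

Step 15
Reactants: 18 2,3-dimethyl enone
Product: 19 (S)-4-(tert-butyldimethylsilyloxy)-2,3,3-trimethyl-1-(trimethylsilyloxy)cyclopent-1-ene
Conditions: Me2CuLi, TMSCl, THF, −78 → −40 °C; Et3N
Reagents that add atoms: lithium dimethylcuprate, [Li+].C[Cu-]C; chlorotrimethylsilane, C[Si](C)(C)Cl
Why: Chlorosilane-accelerated cuprate addition to the tetrasubstituted enone makes the gem-dimethyl carbon C15 (no new stereocentre) and fixes the enol ether double bond between C11 and C12, away from the silyloxy-bearing side.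

Step 16
Reactants: 19 ring C silyl enol ether; 13 C7 enol triflate
Product: 21 C7–C11 coupled ketone with C12 ketone and C14 silyl ether trans to the decalinyl group, via lithium enolate 20 (not isolated)
Conditions: 19, MeLi, THF, 0 °C; then 13, Pd2(dba)3 (cat.), P(t-Bu)3, THF, 23 → 50 °C
Reagents that add atoms: none
Why: Palladium-catalysed α-alkenylation of a ketone enolate: zerovalent palladium inserts into the C7–O bond of the triflate, the regio-defined lithium enolate 20 transmetalates and reductive elimination forms the C7–C11 bond and the quaternary C11; the alkenyl group should enter anti to the C14 silyloxy group, which fixes C11 against the decalin stereocentres, and the alkyl bromide does not compete with the alkenyl triflate in oxidative addition.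

Step 17
Reactants: 21 β-silyloxy ketone
Product: 22 ring C enone (C12 ketone, C13=C14)
Conditions: DBU, CH2Cl2, 23 °C
Reagents that add atoms: none
Why: E1cB elimination of silanolate from the β-silyloxy ketone (C11 is quaternary, so only C13 can be deprotonated); the C14 centre has done its work and is removed, and C11 cannot epimerise.

Step 18
Reactants: 22 ring C enone
Product: 24 β-bromo ketone with C14 bromide cis to the decalinyl group on C11, via bromo silyl enol ether 23 (not isolated)
Conditions: TMSBr, CH2Cl2, −40 → 0 °C; pH 7 buffer, 0 °C
Reagents that add atoms: bromotrimethylsilane, C[Si](C)(C)Br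
Why: Conjugate addition of a halosilane to an enone (O-silylation, bromide attack at the β-carbon C14) gives silyl enol ether 23, hydrolysed on work-up; the addition is reversible and should settle on the epimer with bromine cis to the large C11 substituent (both pseudo-equatorial, trans to the C11 methyl), and no protic acid is present to protonate the two alkenes.

Step 19
Reactants: 24 β-bromo ketone
Product: 25 dibromo diene alcohol with C7=C8 and C4=C5 alkenes and free C12 hydroxyl
Conditions: NaBH4, CeCl3·7H2O, MeOH, −78 °C
Reagents that add atoms: none
Why: Luche reduction under non-basic conditions (no loss of HBr from the β-bromo ketone): hydride attacks C12 from the face of the C11 methyl, opposite the decalinyl substituent and the C14 bromine, so the hydroxyl ends cis to both.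

Step 20
Reactants: 25 dibromo diene alcohol
Product: 26 1,2-dioxolane bridging C7 and C5 with a C4 triethylsilyl peroxide
Conditions: Co(acac)2 (cat.), O2 (1 atm), Et3SiH, ClCH2CH2Cl, 23 °C
Reagents that add atoms: dioxygen, O=O; triethylsilane, CC[SiH](CC)CC
Why: A trivalent cobalt hydride (from Co(acac)2, O2 and Et3SiH) transfers a hydrogen atom to C8 of the less hindered trisubstituted alkene and leaves the tertiary C7 radical, which captures O2. The C7 peroxyl radical adds to C5 of the C4=C5 alkene in a 5-exo-trig closure that forms the 1,2-dioxolane (a 6,7-dioxabicyclo[3.2.1]octane with ring A), and the resulting tertiary C4 radical captures a second O2 and ends as the triethylsilyl peroxide. The closest known reaction is the cobalt-catalysed hydroperoxysilylation of alkenes (Mukaiyama–Isayama), which with 1,4-dienes ends in 1,2-dioxolanes through the same peroxyl radical cyclisation. At C7, O2 is taken up axially on the face opposite the angular methyl because ring C then stays equatorial; an equatorial peroxyl radical could not reach C5. At C5, the one-atom bridge forces the new C–O bond cis and 1,3-diaxial to the C7–O bond, which makes the ring fusion trans. At C4, the second O2 approaches axially and anti to the new C5–O bond, which screens its own face, leaving the methyl equatorial. The step needs initiation at C7=C8 and not at C4=C5; tetrasubstituted alkenes accept hydrogen atoms far more slowly than trisubstituted ones. Secondary alkyl bromides and the free C12 hydroxyl are inert to these conditions.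

Step 21
Reactants: 26 dioxolane silyl peroxide
Product: 27 neoirietetraol
Conditions: Zn, AcOH, THF, 23 °C
Reagents that add atoms: none
Why: Zinc in acetic acid reduces both O–O bonds (the dialkyl peroxide of the dioxolane and the silyl peroxide) to hydroxyl groups without breaking any C–O bond, so C4, C5 and C7 keep their configurations; unactivated secondary alkyl bromides are not reduced by zinc under these conditions.

## Compound list

1 | (S)-Wieland–Miescher ketone (C1 and C7 ketones, C5=C6 alkene, C10 methyl) | C[C@]12CCC(=O)C=C1CCCC2=O | starting material
2 | C1 N-(tert-butyldimethylsilyl)hydrazone of 1 | C[C@]12CCC(=O)C=C1CCCC2=NN[Si](C)(C)C(C)(C)C | intermediate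
3 | bromo dienone: C1(Br)=C2 bromoalkene, C5=C6 enone, C7 ketone | C[C@]12CCC(=O)C=C1CCC=C2Br | intermediate
4 | C4-methylene derivative of 3 | C[C@]12CCC(=O)C=C1C(=C)CC=C2Br | intermediate
5 | C4-methyl enone (C4 epimers) with C1(Br)=C2 bromoalkene | C[C@]12CCC(=O)C=C1C(C)CC=C2Br | intermediate
6 | C7 ethylene acetal with tetrasubstituted C4=C5 alkene and C1(Br)=C2 bromoalkene | C[C@]12CCC3(OCCO3)CC1=C(C)CC=C2Br | intermediate
7 | C7 ethylene acetal with C4=C5 alkene and (1S)-bromide, equatorial and cis to the C10 methyl | C[C@]12CCC3(OCCO3)CC1=C(C)CC[C@@H]2Br | intermediate
8 | bromo enone: C7 ketone, C5=C6 alkene, C4 methyl (C4 epimers), C1 bromide cis to the C10 methyl | C[C@]12CCC(=O)C=C1C(C)CC[C@@H]2Br | intermediate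
9 | cross-conjugated dienone (C5=C6 and C8=C9, C7 ketone; C4 epimers) | C[C@]12C=CC(=O)C=C1C(C)CC[C@@H]2Br | intermediate
10 | potassium trienolate of 9 (O–C7=C6, C5=C4, C8=C9) | C[C@]12C=CC([O-])=CC1=C(C)CC[C@@H]2Br.[K+] | intermediate
11 | dienone with tetrasubstituted C4=C5 alkene and C8=C9–C7=O enone | C[C@]12C=CC(=O)CC1=C(C)CC[C@@H]2Br | intermediate
12 | potassium C7=C8 enolate | C[C@]12CC=C([O-])CC1=C(C)CC[C@@H]2Br.[K+] | intermediate
13 | C7 enol triflate (C7=C8) with C4=C5 alkene and C1 bromide | C[C@]12CC=C(OS(=O)(=O)C(F)(F)F)CC1=C(C)CC[C@@H]2Br | intermediate
14 | (S)-4-(tert-butyldimethylsilyloxy)cyclopent-2-en-1-one | O=C1C=C[C@@H](O[Si](C)(C)C(C)(C)C)C1 | starting material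
15 | (S)-4-(tert-butyldimethylsilyloxy)-2-iodocyclopent-2-en-1-one | O=C1C(I)=C[C@@H](O[Si](C)(C)C(C)(C)C)C1 | intermediate
16 | (S)-4-(tert-butyldimethylsilyloxy)-2-methylcyclopent-2-en-1-one | O=C1C(C)=C[C@@H](O[Si](C)(C)C(C)(C)C)C1 | intermediate
17 | (3S,4S)-4-(tert-butyldimethylsilyloxy)-2,3-dimethyl-1-(trimethylsilyloxy)cyclopent-1-ene | C[C@H]1C(C)=C(O[Si](C)(C)C)C[C@@H]1O[Si](C)(C)C(C)(C)C | intermediate
18 | (S)-4-(tert-butyldimethylsilyloxy)-2,3-dimethylcyclopent-2-en-1-one | CC1=C(C)C(=O)C[C@@H]1O[Si](C)(C)C(C)(C)C | intermediate
19 | (S)-4-(tert-butyldimethylsilyloxy)-2,3,3-trimethyl-1-(trimethylsilyloxy)cyclopent-1-ene | CC1(C)[C@@H](O[Si](C)(C)C(C)(C)C)CC(O[Si](C)(C)C)=C1C | intermediate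
20 | lithium enolate of (S)-4-(tert-butyldimethylsilyloxy)-2,3,3-trimethylcyclopentanone (C11=C12) | CC1(C)[C@@H](O[Si](C)(C)C(C)(C)C)CC([O-])=C1C.[Li+] | intermediate
21 | coupled ketone: C12 ketone, quaternary C11 bonded to C7, C14 silyl ether trans to the decalinyl group | CC1(C)[C@@H](O[Si](C)(C)C(C)(C)C)CC(=O)[C@]1(C)C1=CC[C@]2(C)[C@@H](Br)CCC(C)=C2C1 | intermediate
22 | ring C enone (C12 ketone, C13=C14) | CC1(C)C=CC(=O)[C@]1(C)C1=CC[C@]2(C)[C@@H](Br)CCC(C)=C2C1 | intermediate
23 | C14 bromide with C12 trimethylsilyl enol ether (C12=C13) | CC1(C)[C@H](Br)C=C(O[Si](C)(C)C)[C@]1(C)C1=CC[C@]2(C)[C@@H](Br)CCC(C)=C2C1 | intermediate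
24 | β-bromo ketone: C12 ketone, C14 bromide cis to the decalinyl group | CC1(C)[C@H](Br)CC(=O)[C@]1(C)C1=CC[C@]2(C)[C@@H](Br)CCC(C)=C2C1 | intermediate
25 | dibromo diene alcohol: C7=C8 and C4=C5 alkenes, C12 hydroxyl cis to C14 bromide and to the decalinyl group | CC1(C)[C@H](Br)C[C@H](O)[C@]1(C)C1=CC[C@]2(C)[C@@H](Br)CCC(C)=C2C1 | intermediate
26 | 1,2-dioxolane bridging C7 and C5 (oxygens 1,3-diaxial, anti to the C10 methyl) with C4 triethylsilyl peroxide anti to the C5 oxygen | CC1(C)[C@H](Br)C[C@H](O)[C@]1(C)[C@@]1(OO5)CC[C@]2(C)[C@@H](Br)CC[C@@](C)(OO[Si](CC)(CC)CC)[C@@]25C1 | intermediate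
27 | neoirietetraol | CC1(C)[C@H](Br)C[C@H](O)[C@]1(C)[C@@]1(O)CC[C@]2(C)[C@@H](Br)CC[C@@](C)(O)[C@@]2(O)C1 | target

## Step count and risks

Total step count: 21. Longest linear sequence: 16 steps (steps 1–10 and 16–21, from 1). The ring C branch from 14 is 5 steps (11–15) before the union.

Least certain steps:

**Step 20 (key step).** The C7 peroxyl radical may be reduced to the uncyclised C7 silyl peroxide before it closes onto C5. Oxygen capture at C7 may be poorly face-selective, and capture at C4 on the face that is 1,3-diaxial to the C10 methyl may lose out to capture on the other face. Hydrogen-atom transfer to the tetrasubstituted alkene or abstraction of the doubly allylic C6 hydrogens may compete. Fallback, setting out from 25 and returning at 27, introduces the oxygens one after the other. mCPBA (1 equiv, NaHCO3, CH2Cl2, −20 °C) should epoxidise the more electron-rich tetrasubstituted alkene on the face opposite the C10 methyl to give 4,5-epoxide F1 of the diene alcohol. Mukaiyama hydration of the remaining C7=C8 alkene of F1 with Co(acac)2, O2 and PhSiH3, then PPh3, now with no alkene for the peroxyl radical to add to, gives epoxy alcohol F2 with the new C7 hydroxyl axial. Dilute HClO4 in aqueous THF then opens the epoxide of F2 trans-diaxially at C4 with inversion (Fürst–Plattner) and returns to the route at 27.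

**Step 16.** Reductive elimination at an enolate carbon flanked by the gem-dimethyl carbon may be too slow, so that no coupling occurs or silanolate is lost from 21 under the basic conditions. Facial selectivity at C11 may be low because the directing silyloxy group is two bonds away. Fallback, setting out from 19 and 13 and returning at 21, is a 1,2-addition followed by a 1,2-shift. NCS converts 19 into the α-chloro ketones epimeric at C11, and the epimer with chlorine cis to the silyloxy group, chloro ketone F3 , is separated at this small-molecule stage. 13 is turned with (Me3Sn)2, Pd(PPh3)4 and LiCl into alkenylstannane F4 with tin on C7. Tin–lithium exchange of F4 with MeLi and transmetalation with CeCl3 give an alkenyl nucleophile that adds to the C12 carbonyl of F3 anti to chlorine to give chlorohydrin F5 with the alkenyl group trans to chlorine. Heating the magnesium alkoxide of F5 (EtMgBr, benzene) moves the alkenyl group from C12 to C11 with loss of chloride (semipinacol rearrangement of an α-halo carbinol) and gives 21 with C11 set stereospecifically.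

**Step 18.** Bromide may add on the face opposite the decalinyl group and the adduct may not equilibrate, giving the C14 epimer, or the β-bromo ketone may revert to 22 during work-up. Fallback, setting out from 22 and returning at 25, puts boron on C14 first. Copper-catalysed conjugate borylation (B2pin2, CuCl, NaOt-Bu, MeOH, THF) should deliver boron anti to the decalinyl group and give β-boryl ketone F6 with the boronate trans to that group. Luche reduction of F6 gives boryl alcohol F7 with the C12 hydroxyl cis to the decalinyl group. Formation of the aryl boronate complex of F7 with 3,5-bis(trifluoromethyl)phenyllithium (2 equiv, the first deprotonates the hydroxyl) and bromination with NBS replace boron by bromine with inversion and return to the route at 25.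

**Step 6.** Hydrogen-atom transfer to the tetrasubstituted alkene, abstraction of the doubly allylic C3 hydrogens by alkoxyl radicals, or loss of bromine from the radical may compete with the wanted reduction. Fallback, setting out from 2 and returning at 8, reduces a gem-dibromide instead. CuBr2 and Et3N in MeOH convert the hydrazone into gem-dibromide F8 at C1. One equivalent of Bu3SnH (Et3B, air, −78 °C) removes one bromine from F8 , the α-bromo radical taking hydrogen on the face opposite the angular methyl, to give bromo enone F9 with bromine cis to the C10 methyl and the enone untouched. γ-Methylenation of F9 as in step 3 gives methylene dienone F10 , and hydrogenation of F10 as in step 4 returns to the route at 8 without the acetal detour.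

**Step 1.** Condensation may occur at the conjugated C7 carbonyl or at both carbonyls. Fallback, setting out from 1 and returning at 3, masks the enone first. Ethane-1,2-dithiol and BF3·OEt2 convert the enone carbonyl selectively into dithiolane F11 with the C1 ketone free. KN(SiMe3)2 and PhNTf2 turn F11 into enol triflate F12 of the only enolisable ketone. Nickel-catalysed triflate–bromide exchange on F12 with Ni(cod)2 and LiBr gives bromoalkene dithiolane F13 with the C5=C6 alkene retained. MeI and CaCO3 in aqueous MeCN remove the dithiolane from F13 and return to the route at 3.

## Further compounds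

F1 | step 20 | 4,5-epoxide of 25, oxygen on the face opposite the C10 methyl | CC1(C)[C@H](Br)C[C@H](O)[C@]1(C)C1=CC[C@]2(C)[C@@H](Br)CC[C@](C)(O3)[C@@]23C1
F2 | step 20 | C7 tertiary alcohol of epoxide F1 | CC1(C)[C@H](Br)C[C@H](O)[C@]1(C)[C@@]1(O)CC[C@]2(C)[C@@H](Br)CC[C@](C)(O3)[C@@]23C1
F3 | step 16 | (4S)-2-chloro-4-(tert-butyldimethylsilyloxy)-2,3,3-trimethylcyclopentanone, chlorine cis to the silyloxy group | CC1(C)[C@@H](O[Si](C)(C)C(C)(C)C)CC(=O)[C@@]1(C)Cl
F4 | step 16 | C7 trimethylstannane of the decalin (C7=C8, C4=C5, C1 bromide) | C[C@]12CC=C([Sn](C)(C)C)CC1=C(C)CC[C@@H]2Br
F5 | step 16 | chlorohydrin: C12 tertiary alcohol bearing the decalinyl alkene anti to the C11 chlorine | CC1(C)[C@@H](O[Si](C)(C)C(C)(C)C)C[C@](O)(C2=CC[C@]3(C)[C@@H](Br)CCC(C)=C3C2)[C@@]1(C)Cl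
F6 | step 18 | β-boryl ketone: C14 pinacol boronate trans to the decalinyl group, C12 ketone | CC1(C)[C@@H](B3OC(C)(C)C(C)(C)O3)CC(=O)[C@]1(C)C1=CC[C@]2(C)[C@@H](Br)CCC(C)=C2C1
F7 | step 18 | boryl alcohol: C14 pinacol boronate, C12 hydroxyl cis to the decalinyl group | CC1(C)[C@@H](B3OC(C)(C)C(C)(C)O3)C[C@H](O)[C@]1(C)C1=CC[C@]2(C)[C@@H](Br)CCC(C)=C2C1
F8 | step 6 | C1 gem-dibromide of the Wieland–Miescher enone | C[C@]12CCC(=O)C=C1CCCC2(Br)Br
F9 | step 6 | C1 bromo enone, bromine cis to the C10 methyl | C[C@]12CCC(=O)C=C1CCC[C@@H]2Br
F10 | step 6 | C4-methylene derivative of F9 | C[C@]12CCC(=O)C=C1C(=C)CC[C@@H]2Br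
F11 | step 1 | C7 dithiolane of 1 (C5=C6 retained, C1 ketone free) | C[C@]12CCC3(SCCS3)C=C1CCCC2=O
F12 | step 1 | C1 enol triflate of F11 | C[C@]12CCC3(SCCS3)C=C1CCC=C2OS(=O)(=O)C(F)(F)F
F13 | step 1 | C1 bromoalkene dithiolane | C[C@]12CCC3(SCCS3)C=C1CCC=C2Br
A1 | alternative 1 | cis-fused octalone Diels–Alder adduct with C7=C8 alkene | CC1(C)[C@H](Br)C[C@H](O[Si](C)(C)C(C)(C)C)[C@]1(C)C1=CC[C@]2(C)C(=O)CC[C@@H](O[Si](C)(C)C(C)(C)C)[C@@H]2C1
A2 | alternative 1 | 2-substituted butadiene carrying ring C | CC1(C)[C@H](Br)C[C@H](O[Si](C)(C)C(C)(C)C)[C@]1(C)C(=C)C=C
A3 | alternative 1 | 4-(tert-butyldimethylsilyloxy)-2-methylcyclohex-2-en-1-one | O=C1CC[C@@H](O[Si](C)(C)C(C)(C)C)C=C1C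
A4 | alternative 2 | bromo octalin acetonide with C4=C5 alkene | CC1(C)[C@H](Br)C[C@H](O3)[C@]1(C)[C@@]1(OC3(C)C)CC[C@]2(C)[C@@H](Br)CCC(C)=C2C1
A5 | alternative 2 | cyclodeca-1(10),4-diene acetonide with C5 trimethylsilyl group, both ring alkenes trans in the ring | CC1(C)[C@H](Br)C[C@H](O3)[C@]1(C)[C@@]1(OC3(C)C)CC/C(C)=C/CC/C(C)=C(\[Si](C)(C)C)C1
A6 | alternative 3 | 1-bromo-5-hydroxy trans-decal-4-one C7 ethylene acetal | O1CCOC12CC[C@]3(C)[C@@H](Br)CCC(=O)[C@@]3(O)C2
A7 | alternative 3 | keto aldehyde: C5 ketone, C4 aldehyde, C1 bromide, C7 ethylene acetal | O1CCOC12CC[C@](C)([C@@H](Br)CCC=O)C(=O)C2
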